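Flavan numbering is used throughout: O1, C2, C3, C4, C4a, C5–C8, C8a. Ring A is the benzo ring, ring B the 4-hydroxyphenyl group and ring C the pyran ring.

## The problem

The target 19 is a 2,3-trans-flavan-3-ol. Its dihydropyran ring C is fused at C4a–C8a to a fully differentiated phloroglucinol ring A (5-OMe, 7-OH, 8-prenyl, C6–H) and carries ring B at C2 and a hydroxyl at C3. The only stereocentres are the adjacent C2 (R) and C3 (S). Nothing else in the molecule is chiral, so the absolute configuration has to come from a reagent or catalyst, while the trans relation can be relayed from an (E)-alkene. Ring A raises a regiochemical question: its three oxygens must end as methyl ether, free phenol and ring ether, and the prenyl group must sit at C8 between O7 and O1, not at C6. Three features are fragile: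

- The prenyl double bond cyclises onto a neighbouring phenol under acid, and it rules out hydrogenolysis and electrophilic oxidants once it is in place.
- The electron-rich ring A is nucleophilic at C6 and is easily oxidised.
- The benzylic O1–C2 ether can be opened by a ring B phenoxide through a quinone methide, with loss of the C2 configuration.

The feature that opens the route is that C4 is an unsubstituted methylene on C4a while O1 sits on the neighbouring C8a. O1–C8a–C4a–C4 is therefore the heterodiene of an ortho-quinone methide of ring A, and C2–C3, with aryl on C2, oxygen on C3 and the two trans, is the imprint of an (E)-2-arylethenyl ester.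

## Retrosynthesis

**Protecting groups (19 from 18 from 17).** No skeletal bond is cut. The C3 hydroxyl is traced to the acetate 17 and the two phenols to the silyl ethers of 18. The acetate is what the alkene partner brings, and its weak donor character is needed for the regiochemistry of the ring-forming step. Silyl ethers are chosen because fluoride removes them under buffered, near-neutral conditions. Benzyl ethers would require a hydrogenolysis that saturates the prenyl group, a methyl ether could not be told from the 5-OMe group, and acid-labile acetals would expose the prenyl group and the benzylic ether to acid at the end. O7 must be blocked during ring formation in any case, since a free hydroxyl para to C4 would divert the ortho-quinone methide into a para-quinone methide. The ester is removed first, while no phenoxide can form.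

**Ring C (17 from 10 and 15 through 16).** O1–C2 and C3–C4 are cut together. Cutting O1–C2 alone (cyclisation of a diarylpropanediol) or C4–C4a alone (Friedel–Crafts closure) would leave a linear precursor whose stereocentres and whose bond to the crowded ring A must be made in separate steps. The double cut divides the molecule into two achiral halves of similar size, salicyl alcohol 10 and enol acetate 15, and lets the ring, two bonds and both stereocentres arise in one operation from methide 16. The forward reaction has to deliver four things:

- aryl at C2 and acetoxy at C3;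
- transfer of the (E)-geometry into the trans relation;
- selection of the alkene face that gives 2R,3S;
- capture of 16 by 15 faster than by a second molecule of 10.

**Alkene partner (15 from 14, from 12 and 13, from 11).** The enol C–O bond of 15 is cut in the Baeyer–Villiger sense, which leads to enone 14. This fixes the geometry: the (E)-alkene of 14 comes from a stabilised-ylide Wittig reaction of aldehyde 12 with ylide 13 and is carried through the oxygen insertion with retention. O-Acylation of an arylacetaldehyde enolate would give E/Z mixtures. Aldehyde 12 is the silyl ether of commercial 11.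

**Salicyl alcohol (10 from 9 from 8 from 6).** The C4–C4a bond is cut as a one-carbon electrophile on ring A. Passing through the aldehyde level serves a second purpose. In 8 the hydroxyl ortho to the aldehyde is chelated, which differentiates the two hydroxyls of the formerly symmetric ring, so that only the para one (the future O7) is silylated to 9. Formylation of 6 has no regiochemical choice because its two open positions are equivalent.

**Prenyl group (6 from 5, from 2 and 3 through 4, from 1).** The aryl–prenyl bond is cut. Direct electrophilic prenylation of 1 would give mixtures of C- and O-alkylation at several positions and needs acid. In bis-acetal 2 the carbon between the two acetal oxygens is the only doubly chelated site, so metalation gives 4 there and alkylation with 3 puts the prenyl group between the future O7 and O1. Commercial 1 already carries the methyl ether that becomes the 5-OMe group, and its symmetry removes every other regiochemical question on ring A.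

## Roads not taken

**Alternative 1: ring A built last by benzannulation.**
- Cut: C8–C8a and C6–C7 (with C4a–C8a re-formed), leading to cyclobutenone A1, which already holds the C2/C3 diol as an acetonide, and siloxyalkyne A2.
- Forward key step: heating the two (Danheiser benzannulation) should open A1 to a vinylketene, add A2, and by ring opening and six-electron closure give the hexasubstituted phenol A3.
- Merits: the positions of prenyl, silyloxy and hydroxyl on ring A are fixed by the mechanism. Both stereocentres would come from an asymmetric dihydroxylation of an (E)-alkene, which is reagent-controlled and well understood. In both respects this road is more secure than the chosen one.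
- Weak points: ring A is the part of the target that least needs a de novo construction. A1 requires a long linear synthesis and A2 is a sensitive ynol ether. The annulation runs hot with a prenyl group on board. A3 is not yet a chroman: acetonide cleavage and an O1–C2 closure with clean inversion at a benzylic carbon activated by the 4-silyloxyphenyl group, which tends to ionise, still follow.
- Comparison: the chosen plan has less certain enantiocontrol. It sets against this a ring A available in six steps from a symmetric resorcinol, ring C and both stereocentres in one step, and a far shorter route.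

**Alternative 2: ring-closing metathesis to a flav-3-ene.**
- Cut: the C3=C4 double bond of chromene A5, leading to diene A4, an aryl ether of an enantioenriched aryl vinyl carbinol with a vinyl group on C4a.
- Forward key step: first-generation Grubbs catalyst, RuCl2(PCy3)2(=CHPh), closes ring C. Hydroboration–oxidation anti to the C2 aryl group would then add the C3 hydroxyl.
- Merits: the ring closure is as reliable as any in synthesis, and the C2 configuration is set beforehand by established asymmetric chemistry. In both respects this road is better.
- Weak points: the prenyl group is a third alkene. It can enter the metathesis, closing a seven-membered ring onto the allylic ether or cross-coupling. In the later hydroboration it competes with the C3=C4 bond, so it would have to be introduced late or masked. The O1–C2 ether must be formed between a 2,6-disubstituted phenol and a carbinol that is benzylic, allylic and para-oxygen-activated, where ionisation erodes the configuration. The C3 oxygen and its stereocentre cost further steps.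
- Comparison: the chosen plan sets against the more reliable ring closure the fact that the C3 oxygen arrives in the key step with the right relative configuration, and that no alkene chemistry has to discriminate against the prenyl group.

**Alternative 3: epoxy–arene cyclisation.**
- Cut: C4–C4a, leading to epoxy ether A6, in which both stereocentres are present and C8 is blocked by the prenyl group.
- Forward key step: activation of the terminal epoxide by a fluorinated alcohol solvent or a boron Lewis acid lets C4a attack the epoxide CH2 and gives chroman A7 with the C3 hydroxyl free.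
- Merits: no stereocentre is formed in the key step, so enantiocontrol rests on an asymmetric epoxidation with kinetic resolution and is not in question. Only one ortho position is open. Here this road is better.
- Weak points: the activating medium also meets a prenyl alkene and an O1–C2 benzylic ether that can ionise, which is why ring B must be deactivated as a pivalate. Attack at the inner epoxide carbon would give a dihydrobenzofuran. The real difficulty moves into A6, whose ether bond must be made with inversion between a hindered phenol and a secondary benzylic epoxy carbinol. The route is more linear and needs a third protecting group.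
- Comparison: the chosen plan sets against the secure absolute configuration its convergence, the absence of a Lewis-acid step on a prenylated benzylic ether, and fewer steps.

Key step: step 10

Assumption: no model fixes the sense of induction of a chiral phosphoric acid on an unsubstituted methide. Step 10 is written for the enantiomer of the acid that gives the 2R,3S series; the first run shows which one that is.

Remark: fragments that bring skeletal carbon are numbered reactants. Reagents that deliver only a protecting group or a heteroatom stand on the reagent line.

## Route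

Step 1
Reactants: 1 5-methoxybenzene-1,3-diol (5-methoxyresorcinol)
Product: 2 1-methoxy-3,5-bis(methoxymethoxy)benzene
Conditions: MOMCl (2.5 equiv), i-Pr2NEt, CH2Cl2, 0 °C → rt
Reagents that add atoms: chloromethyl methyl ether, COCCl
Why: O-Alkylation of both phenols to the methoxymethyl ethers; the two acetal groups are the cooperating directing groups for the metalation in step 2.

Step 2
Reactants: 2 1-methoxy-3,5-bis(methoxymethoxy)benzene; 3 1-bromo-3-methylbut-2-ene (prenyl bromide)
Product: 5 5-methoxy-1,3-bis(methoxymethoxy)-2-(3-methylbut-2-enyl)benzene, via aryllithium 4 (not isolated)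
Conditions: n-BuLi, THF, 0 °C; then CuI (10 mol %), 3, −78 °C → rt
Reagents that add atoms: none
Why: Directed ortho-metalation; the carbon between the two acetal oxygens is doubly chelated and is lithiated in preference to the carbons flanked by one acetal and the methyl ether. Copper-catalysed allylic substitution at the primary carbon of 3 then gives the linear prenyl arene.

Step 3
Reactants: 5 5-methoxy-1,3-bis(methoxymethoxy)-2-(3-methylbut-2-enyl)benzene
Product: 6 5-methoxy-2-(3-methylbut-2-enyl)benzene-1,3-diol
Conditions: HCl (1 M in MeOH), 0 °C → rt, stopped at full conversion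
Reagents that add atoms: none
Why: Acid-catalysed acetal exchange with methanol frees both phenols; dilute acid at or below room temperature is the usual way to do this beside a prenyl group without closing it onto the phenol.

Step 4
Reactants: 6 5-methoxy-2-(3-methylbut-2-enyl)benzene-1,3-diol
Product: 8 2,4-dihydroxy-6-methoxy-3-(3-methylbut-2-enyl)benzaldehyde, via iminium chloride 7 (not isolated)
Conditions: POCl3, DMF, MeCN, 0 °C → rt; then aq. NaOAc, rt
Reagents that add atoms: N,N-dimethylformamide, CN(C)C=O; water, O
Why: Vilsmeier–Haack formylation; the two open positions of the symmetric diol are equivalent, so one aldehyde results, and the iminium salt 7 deactivates the ring against a second substitution. The buffered hydrolysis keeps the prenyl group out of strong acid.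

Step 5
Reactants: 8 2,4-dihydroxy-6-methoxy-3-(3-methylbut-2-enyl)benzaldehyde
Product: 9 2-hydroxy-6-methoxy-3-(3-methylbut-2-enyl)-4-(triisopropylsilyloxy)benzaldehyde
Conditions: TIPSCl (1.05 equiv), imidazole, DMF, 0 °C → rt
Reagents that add atoms: chlorotri(propan-2-yl)silane, CC(C)[Si](Cl)(C(C)C)C(C)C
Why: Chemoselective phenol silylation; the 2-hydroxyl is hydrogen-bonded to the aldehyde and less nucleophilic, so the bulky chloride takes the 4-hydroxyl (the future O7). The bulky ether also shields C6 and prevents a para-quinone methide in step 10.

Step 6
Reactants: 9 2-hydroxy-6-methoxy-3-(3-methylbut-2-enyl)-4-(triisopropylsilyloxy)benzaldehyde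
Product: 10 2-(hydroxymethyl)-3-methoxy-6-(3-methylbut-2-enyl)-5-(triisopropylsilyloxy)phenol
Conditions: NaBH4, THF–MeOH, −10 °C; pH 7 phosphate buffer; used without chromatography on silica
Reagents that add atoms: none
Why: Borohydride 1,2-reduction of the aldehyde; low temperature and a neutral quench keep the electron-rich benzylic alcohol from ionising, and the crude product is taken directly into step 10.

Step 7
Reactants: 11 4-hydroxybenzaldehyde
Product: 12 4-(triisopropylsilyloxy)benzaldehyde
Conditions: TIPSCl, imidazole, DMF, rt
Reagents that add atoms: chlorotri(propan-2-yl)silane, CC(C)[Si](Cl)(C(C)C)C(C)C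
Why: Standard silyl ether formation; the triisopropylsilyl group survives the later steps as an aryl ether para to a carbonyl or alkene and keeps ring B a good donor.

Step 8
Reactants: 12 4-(triisopropylsilyloxy)benzaldehyde; 13 1-(triphenylphosphoranylidene)propan-2-one
Product: 14 (E)-4-[4-(triisopropylsilyloxy)phenyl]but-3-en-2-one
Conditions: PhMe, 110 °C
Reagents that add atoms: none
Why: Wittig olefination with a stabilised ylide gives the (E)-enone under neutral conditions, which spare the aryl silyl ether that an aqueous-hydroxide aldol condensation would cleave.

Step 9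
Reactants: 14 (E)-4-[4-(triisopropylsilyloxy)phenyl]but-3-en-2-one
Product: 15 (E)-2-[4-(triisopropylsilyloxy)phenyl]ethenyl acetate
Conditions: KHSO5 (as the triple salt 2KHSO5·KHSO4·K2SO4), dry DMF, rt
Reagents that add atoms: potassium peroxymonosulfate, [K+].[O-]S(=O)(=O)OO
Why: Baeyer–Villiger oxidation; the alkenyl group migrates in preference to methyl with retention of the double-bond geometry, so the (E)-enone gives the (E)-enol acetate. Anhydrous peroxymonosulfate in DMF is a known reagent for this conversion of benzalacetones to styryl acetates.

Step 10
Reactants: 10 2-(hydroxymethyl)-3-methoxy-6-(3-methylbut-2-enyl)-5-(triisopropylsilyloxy)phenol; 15 (E)-2-[4-(triisopropylsilyloxy)phenyl]ethenyl acetate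
Product: 17 (2R,3S)-5-methoxy-8-(3-methylbut-2-enyl)-7-(triisopropylsilyloxy)-2-[4-(triisopropylsilyloxy)phenyl]-3,4-dihydro-2H-chromen-3-yl acetate, via o-quinone methide 16 (not isolated)
Conditions: TRIP [3,3′-bis(2,4,6-triisopropylphenyl)-1,1′-binaphthyl-2,2′-diyl hydrogen phosphate] (10 mol %, enantiomer that gives 2R,3S), 15 (2.5 equiv), 4 Å MS, PhMe, −20 °C, 10 added over 6 h
Reagents that add atoms: none
Why: Proposed new method: the chiral acid ionises the electron-rich salicyl alcohol 10 to the o-quinone methide 16, whose exocyclic CH2 (C4) is attacked by the acetoxy-bearing carbon of 15 while the developing 4-silyloxybenzylic cation at C2 is captured by the methide oxygen, an asynchronous inverse-electron-demand hetero-Diels–Alder reaction; the closest known reaction type is the chiral-phosphoric-acid-catalysed [4+2] cycloaddition of aryl-substituted o-quinone methides with styrenes, enamides and enol ethers, and an unsubstituted methide paired with an enol ester has not been taken through it enantioselectively. Ring C closes by this intermolecular [4+2] cycloaddition, four atoms (O1, C8a, C4a, C4) from 16 and two (C2, C3) from 15, with O1–C2 and C3–C4 formed in one operation. Regiochemistry follows the stronger donor: the 4-silyloxyphenyl group stabilises positive charge at its own carbon far better than an acyloxy group does, as in the known additions of methides to anethole-type styrenes, so aryl ends at C2 and acetoxy at C3. The trans relation of C2 and C3 is carried over from the (E)-alkene by suprafacial addition, whatever the endo or exo orientation. The absolute configuration must come from the phosphate, which stays hydrogen-bonded or ion-paired to the methide oxygen and leaves one face of the diene open; since 15 offers the catalyst no donor to hold, face selection rests on the fit of the aryl group in the binaphthyl pocket, and the configuration is checked by Mosher analysis of 18. The step also needs chemoselectivity for capture of 16 by 15 over attack of a second ring A at C6 and over acid-induced closure of the phenol onto the prenyl group. The bulky silyl ether next to C6, the weak acid, low temperature, excess 15, slow addition of 10 and molecular sieves against hydrolysis of the enol ester are there to secure it.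

Step 11
Reactants: 17 (2R,3S)-5-methoxy-8-(3-methylbut-2-enyl)-7-(triisopropylsilyloxy)-2-[4-(triisopropylsilyloxy)phenyl]-3,4-dihydro-2H-chromen-3-yl acetate
Product: 18 (2R,3S)-5-methoxy-8-(3-methylbut-2-enyl)-7-(triisopropylsilyloxy)-2-[4-(triisopropylsilyloxy)phenyl]-3,4-dihydro-2H-chromen-3-ol
Conditions: K2CO3 (0.3 equiv), MeOH–THF, 0 °C
Reagents that add atoms: none
Why: Base-catalysed transesterification of the secondary acetate with methanol; the C3–O bond is not broken, and with both phenols still silylated no phenoxide can open ring C at O1–C2, so neither stereocentre is at risk.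

Step 12
Reactants: 18 (2R,3S)-5-methoxy-8-(3-methylbut-2-enyl)-7-(triisopropylsilyloxy)-2-[4-(triisopropylsilyloxy)phenyl]-3,4-dihydro-2H-chromen-3-ol
Product: 19 (2R,3S)-2-(4-hydroxyphenyl)-5-methoxy-8-(3-methylbut-2-enyl)-3,4-dihydro-2H-chromene-3,7-diol (8-prenylafzelechin 5-methyl ether)
Conditions: TBAF, AcOH (1:1), THF, 0 °C, argon
Reagents that add atoms: none
Why: Fluoride cleavage of both aryl silyl ethers; acetic acid protonates the phenoxides as they form, which prevents quinone-methide opening of ring C (C2 epimerisation) and air oxidation, and the conditions are too mild to cyclise the prenyl group.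

## Compound list

1 | 5-methoxybenzene-1,3-diol (5-methoxyresorcinol) | COc1cc(O)cc(O)c1 | starting material
2 | 1-methoxy-3,5-bis(methoxymethoxy)benzene | COCOc1cc(OC)cc(OCOC)c1 | intermediate
3 | 1-bromo-3-methylbut-2-ene (prenyl bromide) | CC(C)=CCBr | starting material
4 | [4-methoxy-2,6-bis(methoxymethoxy)phenyl]lithium | [Li]c1c(OCOC)cc(OC)cc1OCOC | intermediate (not isolated)
5 | 5-methoxy-1,3-bis(methoxymethoxy)-2-(3-methylbut-2-enyl)benzene | COCOc1cc(OC)cc(OCOC)c1CC=C(C)C | intermediate
6 | 5-methoxy-2-(3-methylbut-2-enyl)benzene-1,3-diol | COc1cc(O)c(CC=C(C)C)c(O)c1 | intermediate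
7 | [2,4-dihydroxy-6-methoxy-3-(3-methylbut-2-enyl)benzylidene]dimethylammonium chloride | COc1cc(O)c(CC=C(C)C)c(O)c1C=[N+](C)C.[Cl-] | intermediate (not isolated)
8 | 2,4-dihydroxy-6-methoxy-3-(3-methylbut-2-enyl)benzaldehyde | COc1cc(O)c(CC=C(C)C)c(O)c1C=O | intermediate
9 | 2-hydroxy-6-methoxy-3-(3-methylbut-2-enyl)-4-(triisopropylsilyloxy)benzaldehyde | COc1cc(O[Si](C(C)C)(C(C)C)C(C)C)c(CC=C(C)C)c(O)c1C=O | intermediate
10 | 2-(hydroxymethyl)-3-methoxy-6-(3-methylbut-2-enyl)-5-(triisopropylsilyloxy)phenol | COc1cc(O[Si](C(C)C)(C(C)C)C(C)C)c(CC=C(C)C)c(O)c1CO | intermediate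
11 | 4-hydroxybenzaldehyde | O=Cc1ccc(O)cc1 | starting material
12 | 4-(triisopropylsilyloxy)benzaldehyde | O=Cc1ccc(O[Si](C(C)C)(C(C)C)C(C)C)cc1 | intermediate
13 | 1-(triphenylphosphoranylidene)propan-2-one | CC(=O)C=P(c1ccccc1)(c1ccccc1)c1ccccc1 | starting material
14 | (E)-4-[4-(triisopropylsilyloxy)phenyl]but-3-en-2-one | CC(=O)/C=C/c1ccc(O[Si](C(C)C)(C(C)C)C(C)C)cc1 | intermediate
15 | (E)-2-[4-(triisopropylsilyloxy)phenyl]ethenyl acetate | CC(=O)O/C=C/c1ccc(O[Si](C(C)C)(C(C)C)C(C)C)cc1 | intermediate
16 | 5-methoxy-6-methylidene-2-(3-methylbut-2-enyl)-3-(triisopropylsilyloxy)cyclohexa-2,4-dien-1-one | C=C1C(OC)=CC(O[Si](C(C)C)(C(C)C)C(C)C)=C(CC=C(C)C)C1=O | intermediate (not isolated)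
17 | (2R,3S)-5-methoxy-8-(3-methylbut-2-enyl)-7-(triisopropylsilyloxy)-2-[4-(triisopropylsilyloxy)phenyl]-3,4-dihydro-2H-chromen-3-yl acetate | COc1cc(O[Si](C(C)C)(C(C)C)C(C)C)c(CC=C(C)C)c2c1C[C@H](OC(C)=O)[C@@H](c1ccc(O[Si](C(C)C)(C(C)C)C(C)C)cc1)O2 | intermediate
18 | (2R,3S)-5-methoxy-8-(3-methylbut-2-enyl)-7-(triisopropylsilyloxy)-2-[4-(triisopropylsilyloxy)phenyl]-3,4-dihydro-2H-chromen-3-ol | COc1cc(O[Si](C(C)C)(C(C)C)C(C)C)c(CC=C(C)C)c2c1C[C@H](O)[C@@H](c1ccc(O[Si](C(C)C)(C(C)C)C(C)C)cc1)O2 | intermediate
19 | (2R,3S)-2-(4-hydroxyphenyl)-5-methoxy-8-(3-methylbut-2-enyl)-3,4-dihydro-2H-chromene-3,7-diol (8-prenylafzelechin 5-methyl ether) | COc1cc(O)c(CC=C(C)C)c2c1C[C@H](O)[C@@H](c1ccc(O)cc1)O2 | target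

## Step count and least certain steps

Total: 12 steps (steps 1–6 ring A fragment, 7–9 ring B fragment, 10 union, 11–12 deprotection). Longest linear sequence: 9 steps (1–6, 10–12).

**Step 10 (key step, proposed new method).** The most likely failure is poor facial selectivity, because the enol acetate offers the chiral phosphate no hydrogen-bond donor and the methide carries no substituent to differentiate its faces. Second in likelihood are self-condensation of the methide with the C6 position of another ring A and acyl transfer from 15 to the benzylic hydroxyl of 10. The fallback uses only known chemistry, sets out from 10 and 15, and returns at 18.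
- The cycloaddition is run with an achiral acid, diphenyl hydrogen phosphate, in CH2Cl2 at 0 °C. This is the established racemic [4+2] addition of o-quinone methides to donor-substituted styrenes and should give the racemic trans acetate F1.
- Methanolysis (K2CO3, MeOH) gives the racemic alcohol F2.
- Acylation with (1S,4R)-camphanic chloride (Et3N, DMAP, CH2Cl2) gives the (2R,3S)-camphanate F3 and the (2S,3R)-camphanate F4, which are diastereomers and are separated by chromatography or crystallisation.
- Methanolysis of F3 (K2CO3, MeOH) gives 18.

**Step 6.** The borate of the electron-rich salicyl alcohol may ionise to the methide, which borohydride then reduces to the methyl compound (over-reduction), and the product may ionise on acidic supports during isolation. The fallback avoids the aldehyde and the hydride, sets out from 6 and returns at 10.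
- Mono-silylation of the symmetric diol (TIPSCl 1 equiv, imidazole, DMF; diol and bis-ether recycled) gives the monosilyl ether F5.
- Nagata ortho-hydroxymethylation (PhB(OH)2, paraformaldehyde, cat. propionic acid, PhMe, reflux with water removal) can only occur at the single free position ortho to the hydroxyl and gives the storable benzodioxaborine F6.
- Exchange with propane-1,3-diol in THF at rt releases 10 under neutral conditions directly before step 10.

**Step 9.** The peroxide may epoxidise the electron-rich enol acetate once it has formed, and the enol ester may hydrolyse during isolation. The fallback sets out from 12 and returns at 15.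
- Wittig reaction with the ylide from (methoxymethyl)triphenylphosphonium chloride and KOt-Bu in THF gives the enol ether F7 as an E/Z mixture.
- Hydrolysis with aqueous formic acid gives the arylacetaldehyde F8.
- O-Acetylation of its enolate (Ac2O, KOAc, 100 °C) gives 15 together with its (Z)-isomer. The (Z)-isomer must be removed by chromatography because it would lead to the 2,3-cis series.

**Step 2.** The alkylation may proceed with allylic transposition (attack through the tertiary terminus of 3), and metalation may partly occur at the carbon between the acetal and the methyl ether. The fallback removes the first problem, sets out from 2 through aryllithium 4 and returns at 5.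
- Trapping 4 with allyl bromide, for which both modes of substitution give the same product, yields the allyl arene F9.
- Cross-metathesis of F9 with excess 2-methylbut-2-ene (second-generation Grubbs catalyst, RuCl2(H2IMes)(PCy3)(=CHPh), CH2Cl2, 40 °C) gives 5.

## Further compounds

F1 | step 10 | racemic trans-5-methoxy-8-(3-methylbut-2-enyl)-7-(triisopropylsilyloxy)-2-[4-(triisopropylsilyloxy)phenyl]-3,4-dihydro-2H-chromen-3-yl acetate (1:1 mixture of the 2R,3S and 2S,3R enantiomers) | COc1cc(O[Si](C(C)C)(C(C)C)C(C)C)c(CC=C(C)C)c2c1C[C@H](OC(C)=O)[C@@H](c1ccc(O[Si](C(C)C)(C(C)C)C(C)C)cc1)O2.COc1cc(O[Si](C(C)C)(C(C)C)C(C)C)c(CC=C(C)C)c2c1C[C@@H](OC(C)=O)[C@H](c1ccc(O[Si](C(C)C)(C(C)C)C(C)C)cc1)O2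
F2 | step 10 | racemic trans-5-methoxy-8-(3-methylbut-2-enyl)-7-(triisopropylsilyloxy)-2-[4-(triisopropylsilyloxy)phenyl]-3,4-dihydro-2H-chromen-3-ol (1:1 mixture of the 2R,3S and 2S,3R enantiomers) | COc1cc(O[Si](C(C)C)(C(C)C)C(C)C)c(CC=C(C)C)c2c1C[C@H](O)[C@@H](c1ccc(O[Si](C(C)C)(C(C)C)C(C)C)cc1)O2.COc1cc(O[Si](C(C)C)(C(C)C)C(C)C)c(CC=C(C)C)c2c1C[C@@H](O)[C@H](c1ccc(O[Si](C(C)C)(C(C)C)C(C)C)cc1)O2
F3 | step 10 | (2R,3S)-5-methoxy-8-(3-methylbut-2-enyl)-7-(triisopropylsilyloxy)-2-[4-(triisopropylsilyloxy)phenyl]-3,4-dihydro-2H-chromen-3-yl (1S,4R)-4,7,7-trimethyl-3-oxo-2-oxabicyclo[2.2.1]heptane-1-carboxylate | COc1cc(O[Si](C(C)C)(C(C)C)C(C)C)c(CC=C(C)C)c2c1C[C@H](OC(=O)[C@@]13CC[C@@](C)(C(=O)O1)C3(C)C)[C@@H](c1ccc(O[Si](C(C)C)(C(C)C)C(C)C)cc1)O2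
F4 | step 10 | (2S,3R)-5-methoxy-8-(3-methylbut-2-enyl)-7-(triisopropylsilyloxy)-2-[4-(triisopropylsilyloxy)phenyl]-3,4-dihydro-2H-chromen-3-yl (1S,4R)-4,7,7-trimethyl-3-oxo-2-oxabicyclo[2.2.1]heptane-1-carboxylate | COc1cc(O[Si](C(C)C)(C(C)C)C(C)C)c(CC=C(C)C)c2c1C[C@@H](OC(=O)[C@@]13CC[C@@](C)(C(=O)O1)C3(C)C)[C@H](c1ccc(O[Si](C(C)C)(C(C)C)C(C)C)cc1)O2
F5 | step 6 | 5-methoxy-2-(3-methylbut-2-enyl)-3-(triisopropylsilyloxy)phenol | COc1cc(O)c(CC=C(C)C)c(O[Si](C(C)C)(C(C)C)C(C)C)c1
F6 | step 6 | 5-methoxy-8-(3-methylbut-2-enyl)-2-phenyl-7-(triisopropylsilyloxy)-4H-1,3,2-benzodioxaborine | COc1cc(O[Si](C(C)C)(C(C)C)C(C)C)c(CC=C(C)C)c2OB(c3ccccc3)OCc12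
F7 | step 9 | 1-(2-methoxyethenyl)-4-(triisopropylsilyloxy)benzene (E/Z mixture) | COC=Cc1ccc(O[Si](C(C)C)(C(C)C)C(C)C)cc1
F8 | step 9 | 2-[4-(triisopropylsilyloxy)phenyl]acetaldehyde | O=CCc1ccc(O[Si](C(C)C)(C(C)C)C(C)C)cc1
F9 | step 2 | 5-methoxy-1,3-bis(methoxymethoxy)-2-(prop-2-enyl)benzene | COCOc1cc(OC)cc(OCOC)c1CC=C
A1 | alternative 1 | 4-{[(4S,5S)-2,2-dimethyl-5-[4-(triisopropylsilyloxy)phenyl]-1,3-dioxolan-4-yl]methyl}-3-methoxycyclobut-2-en-1-one | COC1=CC(=O)C1C[C@@H]2OC(C)(C)O[C@H]2c3ccc(O[Si](C(C)C)(C(C)C)C(C)C)cc3
A2 | alternative 1 | triisopropyl[(5-methylhex-4-en-1-yn-1-yl)oxy]silane | CC(C)=CCC#CO[Si](C(C)C)(C(C)C)C(C)C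
A3 | alternative 1 | 2-{[(4S,5S)-2,2-dimethyl-5-[4-(triisopropylsilyloxy)phenyl]-1,3-dioxolan-4-yl]methyl}-3-methoxy-6-(3-methylbut-2-enyl)-5-(triisopropylsilyloxy)phenol | COc1cc(O[Si](C(C)C)(C(C)C)C(C)C)c(CC=C(C)C)c(O)c1C[C@@H]2OC(C)(C)O[C@H]2c3ccc(O[Si](C(C)C)(C(C)C)C(C)C)cc3
A4 | alternative 2 | {4-[(1S)-1-[2-ethenyl-3-methoxy-6-(3-methylbut-2-enyl)-5-(triisopropylsilyloxy)phenoxy]prop-2-en-1-yl]phenoxy}triisopropylsilane | COc1cc(O[Si](C(C)C)(C(C)C)C(C)C)c(CC=C(C)C)c(O[C@@H](C=C)c2ccc(O[Si](C(C)C)(C(C)C)C(C)C)cc2)c1C=C
A5 | alternative 2 | (2S)-5-methoxy-8-(3-methylbut-2-enyl)-7-(triisopropylsilyloxy)-2-[4-(triisopropylsilyloxy)phenyl]-2H-chromene | COc1cc(O[Si](C(C)C)(C(C)C)C(C)C)c(CC=C(C)C)c2c1C=C[C@@H](c1ccc(O[Si](C(C)C)(C(C)C)C(C)C)cc1)O2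
A6 | alternative 3 | 4-[(R)-[5-methoxy-2-(3-methylbut-2-enyl)-3-(triisopropylsilyloxy)phenoxy][(2S)-oxiran-2-yl]methyl]phenyl 2,2-dimethylpropanoate | COc1cc(O[Si](C(C)C)(C(C)C)C(C)C)c(CC=C(C)C)c(O[C@H](c2ccc(OC(=O)C(C)(C)C)cc2)[C@@H]2CO2)c1
A7 | alternative 3 | 4-[(2R,3S)-3-hydroxy-5-methoxy-8-(3-methylbut-2-enyl)-7-(triisopropylsilyloxy)-3,4-dihydro-2H-chromen-2-yl]phenyl 2,2-dimethylpropanoate | COc1cc(O[Si](C(C)C)(C(C)C)C(C)C)c(CC=C(C)C)c2c1C[C@H](O)[C@@H](c1ccc(OC(=O)C(C)(C)C)cc1)O2
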